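**Plan**
- Target read as units 1 to 4 from the top (unit 2 is the (2S,3S) series; ring C is 3,4-cis in units 1 and 2 and 3,4-trans in unit 3). Retrosynthetic cuts: unit 3 C4–unit 4 C6, then unit 2 C4–unit 3 C8, then unit 1 C4–unit 2 C6.
- Forward: a C6-lithiated unit 2 adds to the C4 ketone of unit 1; unit 2 C4 is oxidised to the ketone and a C8-lithiated unit 3 adds; one double ionic hydrogenation gives the trimer. C4 of unit 3 is then oxidised, all free ring A carbons are capped with bromine, the trimer cation is joined to unit 4, and one hydrogenolysis finishes.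
- Enabling feature: C4 of unit 3 is benzylic and ortho/para to three oxygens of its ring A (O1 through C8a, O5, O7), so its C4–O bond ionises to a planar para-quinone-methide-type cation. C6 of unit 4 lies between O5 and O7 and para to C8a–O1, and is the only free ring A carbon once C8 carries bromine.
- Stereochemistry: C2 and C3 of every unit come from (−)- and (+)-epicatechin. C4 of units 1 and 2 is set by hydride delivery anti to the C2 aryl and C3 benzyloxy groups (3,4-cis). C4 of unit 3 is set by arene attack anti to the same groups on the planar cation (3,4-trans), both C4 epimers of the precursor converging.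
- Helpers (benzyl ethers, five bromine caps, the 2-ethoxyethoxy leaving group) are all gone after the last step.

Key step: step 15

Remark: (+)-epicatechin, the (2S,3S) enantiomer, is taken as a purchasable starting material. Ring letters follow flavan usage (ring A = 5,7-dioxygenated benzo ring, ring B = catechol ring, ring C = pyran ring).

**Route**

Step 1
Reactants: 1 (−)-epicatechin
Product: 2 3,5,7,3',4'-penta-O-benzyl-(−)-epicatechin
Conditions: NaH (6 equiv), BnBr (6 equiv), DMF, −20 → 20 °C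
Reagents that add atoms: benzyl bromide BrCc1ccccc1
Why: Williamson etherification in which NaH deprotonates the four phenols and the C3 hydroxyl and each oxygen anion displaces bromide, the low temperature limiting C-benzylation of ring A and leaving C2 and C3 untouched.

Step 2
Reactants: 2 3,5,7,3',4'-penta-O-benzyl-(−)-epicatechin
Product: 3 4β-hydroxy-penta-O-benzyl-(−)-epicatechin
Conditions: DDQ (1.5 equiv), CH2Cl2/H2O, 20 °C
Reagents that add atoms: water O
Why: DDQ benzylic oxidation in which hydride abstraction from C4 gives the cation stabilised by O1, O5 and O7 of ring A and water adds trans to the C3 benzyloxy group, the C4 configuration being lost again in step 3.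

Step 3
Reactants: 3 4β-hydroxy-penta-O-benzyl-(−)-epicatechin
Product: 4 penta-O-benzyl-4-oxo-epicatechin, the 2,3-cis flavan-4-one
Conditions: (n-Pr)4NRuO4 (5 mol %), NMO, 4 Å MS, CH2Cl2, 20 °C
Reagents that add atoms: none
Why: Ley–Griffith oxidation of the secondary benzylic alcohol to the ketone under neutral conditions that spare the enolisable 2,3-cis C3 centre.

Step 4
Reactants: 2 3,5,7,3',4'-penta-O-benzyl-(−)-epicatechin
Product: 5 8-bromo-penta-O-benzyl-(−)-epicatechin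
Conditions: NBS (1.0 equiv), CH2Cl2, −40 → 0 °C
Reagents that add atoms: N-bromosuccinimide O=C1CCC(=O)N1Br
Why: Electrophilic aromatic bromination of the trioxygenated ring A, which should take place at C8 because C6 is flanked by two benzyloxy groups.

Step 5
Reactants: 6 (+)-epicatechin
Product: 7 3,5,7,3',4'-penta-O-benzyl-(+)-epicatechin
Conditions: NaH (6 equiv), BnBr (6 equiv), DMF, −20 → 20 °C
Reagents that add atoms: benzyl bromide BrCc1ccccc1
Why: Williamson etherification as in step 1, carried out in the enantiomeric series.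

Step 6
Reactants: 7 3,5,7,3',4'-penta-O-benzyl-(+)-epicatechin
Product: 8 4-hydroxy-penta-O-benzyl-(+)-epicatechin (OH trans to the C3 benzyloxy group)
Conditions: DDQ (1.5 equiv), CH2Cl2/H2O, 20 °C
Reagents that add atoms: water O
Why: DDQ benzylic oxidation as in step 2, placing at C4 the oxygen that later becomes the ketone of unit 2.

Step 7
Reactants: 8 4-hydroxy-penta-O-benzyl-(+)-epicatechin
Product: 9 8-bromo-4-hydroxy-penta-O-benzyl-(+)-epicatechin
Conditions: NBS (1.0 equiv), CH2Cl2, −40 → 0 °C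
Reagents that add atoms: N-bromosuccinimide O=C1CCC(=O)N1Br
Why: Electrophilic aromatic bromination at C8 as in step 4, the bromine forcing the next halogen to C6 and later serving as a cap.

Step 8
Reactants: 9 8-bromo-4-hydroxy-penta-O-benzyl-(+)-epicatechin
Product: 10 8-bromo-6-iodo-4-hydroxy-penta-O-benzyl-(+)-epicatechin
Conditions: NIS (1.2 equiv), MeCN/CH2Cl2, 0 → 20 °C, dark, no acid
Reagents that add atoms: N-iodosuccinimide O=C1CCC(=O)N1I
Why: Electrophilic aromatic iodination at C6, the last free carbon of ring A, run without acid so that the ionisable C4 carbinol survives.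

Step 9
Reactants: 10 8-bromo-6-iodo-4-hydroxy-penta-O-benzyl-(+)-epicatechin; 4 penta-O-benzyl-4-oxo-epicatechin
Product: 12 unit 1–unit 2 diol, via 6-lithio unit 2 sodium alkoxide 11 (not isolated)
Conditions: 10, NaH (1.1 equiv), THF, 0 °C; t-BuLi (2.0 equiv), −95 °C; 4, −95 → −40 °C; aq NH4Cl
Reagents that add atoms: none
Why: With the hydroxyl masked as its sodium alkoxide, iodine–lithium exchange (much faster for iodide than for bromide) gives aryllithium 11, whose 1,2-addition to ketone 4 anti to the C2 aryl and C3 benzyloxy groups forms the unit 1 C4–unit 2 C6 bond, the carbinol configuration being erased in step 12.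

Step 10
Reactants: 12 unit 1–unit 2 diol
Product: 13 unit 1–unit 2 keto alcohol (ketone at C4 of unit 2)
Conditions: (n-Pr)4NRuO4 (5 mol %), NMO, 4 Å MS, CH2Cl2, 20 °C
Reagents that add atoms: none
Why: Ley–Griffith oxidation converts the secondary C4 alcohol of unit 2 into the ketone, whereas the tertiary carbinol cannot be oxidised.

Step 11
Reactants: 5 8-bromo-penta-O-benzyl-(−)-epicatechin; 13 unit 1–unit 2 keto alcohol
Product: 15 trimer bis(tertiary carbinol), via 8-lithio unit 3 reagent 14 (not isolated)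
Conditions: 5 (2.5 equiv), t-BuLi (5.0 equiv), THF, −78 °C; 13, −78 → −40 °C; aq NH4Cl
Reagents that add atoms: none
Why: Bromine–lithium exchange on 5 gives aryllithium 14, one equivalent of which removes the carbinol proton of 13 while a second adds 1,2 to the unit 2 ketone anti to its C2 aryl and C3 benzyloxy groups, forming the unit 2 C4–unit 3 C8 bond, the carbinol configuration being erased in step 12.

Step 12
Reactants: 15 trimer bis(tertiary carbinol)
Product: 16 protected trimer (unit 2 brominated at C8)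
Conditions: Bu3SnH (6 equiv), TFA (10 equiv), CH2Cl2, 0 °C
Reagents that add atoms: none
Why: Ionic hydrogenation in which TFA ionises each tertiary carbinol to a bis(trialkoxyaryl)methyl cation and Bu3SnH delivers hydride to the face of ring C opposite the C2 aryl and C3 benzyloxy groups, so that the 3,4-cis centres C4 of unit 1 and C4 of unit 2 are both set by substrate control in one operation.

Step 13
Reactants: 16 protected trimer
Product: 17 protected trimer with a 2-ethoxyethoxy group at C4 of unit 3 (both C4 epimers)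
Conditions: DDQ (1.5 equiv), 2-ethoxyethanol (5 equiv), CH2Cl2, 20 °C
Reagents that add atoms: 2-ethoxyethanol CCOCCO
Why: DDQ benzylic oxidation with trapping by the alcohol, selective because only unit 3 offers an unhindered C4 methylene on a bromine-free ring A whereas the C4–H bonds of units 1 and 2 are diarylmethine hydrogens buried between ortho benzyloxy groups, and both C4 epimers of the ether are usable.

Step 14
Reactants: 17 protected trimer 2-ethoxyethyl ether
Product: 18 tetrabromo trimer 2-ethoxyethyl ether (Br at C6 and C8 of unit 1, C8 of unit 2, C6 of unit 3)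
Conditions: NBS (3.2 equiv), NaHCO3, CH2Cl2, −40 → 0 °C
Reagents that add atoms: N-bromosuccinimide O=C1CCC(=O)N1Br
Why: Electrophilic aromatic bromination of the three remaining ring A C–H positions, buffered to protect the C4 ether, so that no nucleophilic ring A carbon is left in the electrophile.

Step 15
Reactants: 18 tetrabromo trimer 2-ethoxyethyl ether; 5 8-bromo-penta-O-benzyl-(−)-epicatechin
Product: 20 protected pentabromo tetramer, via unit 3 C4 cation 19 (not isolated)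
Conditions: 18 (1 equiv), 5 (3 equiv), TMSOTf (0.3 equiv), 4 Å MS, CH2Cl2, −78 → −30 °C; Et3N quench
Reagents that add atoms: none
Why: TMSOTf ionises the C4–O bond of unit 3 in 18 to the planar benzylic cation 19, a para-quinone-methide-type oxocarbenium ion stabilised by O1, O5 and O7 of its ring A, and C6 of 5 attacks it in a Friedel–Crafts alkylation that ends with loss of the C6 proton. The closest known reaction type is the Lewis acid-mediated arylation of flavan-4-yl ethers used to form interflavan bonds, here with halogen-capped partners. No ring is closed. The one new stereocentre, C4 of unit 3, is controlled by the C2 aryl and C3 benzyloxy groups of ring C of the same unit, which shield one face so that the arene adds to the other and gives the 3,4-trans (4β) bond; because both C4 epimers of 18 give the same cation, the step is stereoconvergent. The step needs site selectivity for C6 over C8 of unit 4, secured by the C8 bromine of 5, and cross-coupling over self-condensation, secured by bromine at every other free ring A carbon (unit 1 C6 and C8, unit 2 C8, unit 3 C6), so that C6 of 5 is the only unsubstituted carbon of a 1,3,5-trioxygenated ring in the flask.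

Step 16
Reactants: 20 protected pentabromo tetramer
Product: 21 CNP0120618.3
Conditions: H2 (1 atm), Pd(OH)2 on carbon, Et3N (6 equiv), THF/MeOH/H2O, 20 °C
Reagents that add atoms: none
Why: Hydrogenolysis over Pd(OH)2 cleaves the twenty benzyl ethers and the five aryl C–Br bonds, Et3N taking up the HBr that would otherwise cleave the acid-labile interflavan bonds, and no stereocentre is touched.

**Compound list**

1 | (−)-epicatechin, (2R,3R)-2-(3,4-dihydroxyphenyl)chromane-3,5,7-triol | Oc1cc(O)c2c(c1)O[C@H](c1ccc(O)c(O)c1)[C@H](O)C2 | starting material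

2 | 3,5,7,3',4'-penta-O-benzyl-(−)-epicatechin | O(Cc9ccccc9)c1cc(OCc9ccccc9)c2c(c1)O[C@H](c1ccc(OCc9ccccc9)c(OCc9ccccc9)c1)[C@H](OCc9ccccc9)C2 | intermediate

3 | 4β-hydroxy-3,5,7,3',4'-penta-O-benzyl-(−)-epicatechin (C4 OH trans to the C3 benzyloxy group) | O(Cc9ccccc9)c1cc(OCc9ccccc9)c2c(c1)O[C@H](c1ccc(OCc9ccccc9)c(OCc9ccccc9)c1)[C@H](OCc9ccccc9)[C@H]2O | intermediate

4 | (2R,3S)-3,5,7-tris(benzyloxy)-2-[3,4-bis(benzyloxy)phenyl]chroman-4-one (2,3-cis; C4 ketone of 2) | O(Cc9ccccc9)c1cc(OCc9ccccc9)c2c(c1)O[C@H](c1ccc(OCc9ccccc9)c(OCc9ccccc9)c1)[C@H](OCc9ccccc9)C2=O | intermediate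

5 | 8-bromo-3,5,7,3',4'-penta-O-benzyl-(−)-epicatechin | O(Cc9ccccc9)c1cc(OCc9ccccc9)c2c(c1Br)O[C@H](c1ccc(OCc9ccccc9)c(OCc9ccccc9)c1)[C@H](OCc9ccccc9)C2 | intermediate

6 | (+)-epicatechin (ent-epicatechin), (2S,3S)-2-(3,4-dihydroxyphenyl)chromane-3,5,7-triol | Oc1cc(O)c2c(c1)O[C@@H](c1ccc(O)c(O)c1)[C@@H](O)C2 | starting material

7 | 3,5,7,3',4'-penta-O-benzyl-(+)-epicatechin | O(Cc9ccccc9)c1cc(OCc9ccccc9)c2c(c1)O[C@@H](c1ccc(OCc9ccccc9)c(OCc9ccccc9)c1)[C@@H](OCc9ccccc9)C2 | intermediate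

8 | 4-hydroxy-3,5,7,3',4'-penta-O-benzyl-(+)-epicatechin (C4 OH trans to the C3 benzyloxy group; mirror image of 3) | O(Cc9ccccc9)c1cc(OCc9ccccc9)c2c(c1)O[C@@H](c1ccc(OCc9ccccc9)c(OCc9ccccc9)c1)[C@@H](OCc9ccccc9)[C@@H]2O | intermediate

9 | 8-bromo-4-hydroxy-3,5,7,3',4'-penta-O-benzyl-(+)-epicatechin | O(Cc9ccccc9)c1cc(OCc9ccccc9)c2c(c1Br)O[C@@H](c1ccc(OCc9ccccc9)c(OCc9ccccc9)c1)[C@@H](OCc9ccccc9)[C@@H]2O | intermediate

10 | 8-bromo-6-iodo-4-hydroxy-3,5,7,3',4'-penta-O-benzyl-(+)-epicatechin | O(Cc9ccccc9)c1c(I)c(OCc9ccccc9)c2c(c1Br)O[C@@H](c1ccc(OCc9ccccc9)c(OCc9ccccc9)c1)[C@@H](OCc9ccccc9)[C@@H]2O | intermediate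

11 | 6-lithio derivative of 10 as its sodium C4 alkoxide (bromine retained) | O(Cc9ccccc9)c1c([Li])c(OCc9ccccc9)c2c(c1Br)O[C@@H](c1ccc(OCc9ccccc9)c(OCc9ccccc9)c1)[C@@H](OCc9ccccc9)[C@@H]2O[Na] | intermediate

12 | unit 1–unit 2 diol: C4 of penta-O-benzyl-epicatechin (tertiary carbinol, aryl expected trans to the C3 benzyloxy group) bonded to C6 of 8-bromo-4-hydroxy-penta-O-benzyl-ent-epicatechin | O(Cc9ccccc9)c1cc(OCc9ccccc9)c2c(c1)O[C@H](c1ccc(OCc9ccccc9)c(OCc9ccccc9)c1)[C@H](OCc9ccccc9)[C@@]2(O)c1c(OCc9ccccc9)c(Br)c2c(c1OCc9ccccc9)[C@@H](O)[C@H](OCc9ccccc9)[C@H](c1ccc(OCc9ccccc9)c(OCc9ccccc9)c1)O2 | intermediate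

13 | unit 1–unit 2 keto alcohol: 12 with a ketone at C4 of unit 2 | O(Cc9ccccc9)c1cc(OCc9ccccc9)c2c(c1)O[C@H](c1ccc(OCc9ccccc9)c(OCc9ccccc9)c1)[C@H](OCc9ccccc9)[C@@]2(O)c1c(OCc9ccccc9)c(Br)c2c(c1OCc9ccccc9)C(=O)[C@H](OCc9ccccc9)[C@H](c1ccc(OCc9ccccc9)c(OCc9ccccc9)c1)O2 | intermediate

14 | 8-lithio-3,5,7,3',4'-penta-O-benzyl-(−)-epicatechin | O(Cc9ccccc9)c1cc(OCc9ccccc9)c2c(c1[Li])O[C@H](c1ccc(OCc9ccccc9)c(OCc9ccccc9)c1)[C@H](OCc9ccccc9)C2 | intermediate

15 | trimer bis(tertiary carbinol): 13 with C8 of penta-O-benzyl-epicatechin added to the unit 2 ketone (aryl expected trans to the C3 benzyloxy group) | O(Cc9ccccc9)c1cc(OCc9ccccc9)c2c(c1)O[C@H](c1ccc(OCc9ccccc9)c(OCc9ccccc9)c1)[C@H](OCc9ccccc9)[C@@]2(O)c1c(OCc9ccccc9)c(Br)c2c(c1OCc9ccccc9)[C@](c1c(OCc9ccccc9)cc(OCc9ccccc9)c3c1O[C@H](c1ccc(OCc9ccccc9)c(OCc9ccccc9)c1)[C@H](OCc9ccccc9)C3)(O)[C@H](OCc9ccccc9)[C@H](c1ccc(OCc9ccccc9)c(OCc9ccccc9)c1)O2 | intermediate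

16 | protected trimer: penta-O-benzyl-epicatechin-(4α→6)-8-bromo-penta-O-benzyl-ent-epicatechin-(4β→8)-penta-O-benzyl-epicatechin (ring C 3,4-cis in units 1 and 2) | O(Cc9ccccc9)c1cc(OCc9ccccc9)c2c(c1)O[C@H](c1ccc(OCc9ccccc9)c(OCc9ccccc9)c1)[C@H](OCc9ccccc9)[C@@H]2c1c(OCc9ccccc9)c(Br)c2c(c1OCc9ccccc9)[C@H](c1c(OCc9ccccc9)cc(OCc9ccccc9)c3c1O[C@H](c1ccc(OCc9ccccc9)c(OCc9ccccc9)c1)[C@H](OCc9ccccc9)C3)[C@H](OCc9ccccc9)[C@H](c1ccc(OCc9ccccc9)c(OCc9ccccc9)c1)O2 | intermediate

17 | 16 carrying a 2-ethoxyethoxy group at C4 of unit 3 (both C4 epimers, centre left undefined) | O(Cc9ccccc9)c1cc(OCc9ccccc9)c2c(c1)O[C@H](c1ccc(OCc9ccccc9)c(OCc9ccccc9)c1)[C@H](OCc9ccccc9)[C@@H]2c1c(OCc9ccccc9)c(Br)c2c(c1OCc9ccccc9)[C@H](c1c(OCc9ccccc9)cc(OCc9ccccc9)c3c1O[C@H](c1ccc(OCc9ccccc9)c(OCc9ccccc9)c1)[C@H](OCc9ccccc9)C3OCCOCC)[C@H](OCc9ccccc9)[C@H](c1ccc(OCc9ccccc9)c(OCc9ccccc9)c1)O2 | intermediate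

18 | 17 with bromine also at C6 and C8 of unit 1 and C6 of unit 3 (tetrabromide) | O(Cc9ccccc9)c1c(Br)c(OCc9ccccc9)c2c(c1Br)O[C@H](c1ccc(OCc9ccccc9)c(OCc9ccccc9)c1)[C@H](OCc9ccccc9)[C@@H]2c1c(OCc9ccccc9)c(Br)c2c(c1OCc9ccccc9)[C@H](c1c(OCc9ccccc9)c(Br)c(OCc9ccccc9)c3c1O[C@H](c1ccc(OCc9ccccc9)c(OCc9ccccc9)c1)[C@H](OCc9ccccc9)C3OCCOCC)[C@H](OCc9ccccc9)[C@H](c1ccc(OCc9ccccc9)c(OCc9ccccc9)c1)O2 | intermediate

19 | C4 cation of unit 3 formed from 18 by loss of 2-ethoxyethoxide | O(Cc9ccccc9)c1c(Br)c(OCc9ccccc9)c2c(c1Br)O[C@H](c1ccc(OCc9ccccc9)c(OCc9ccccc9)c1)[C@H](OCc9ccccc9)[C@@H]2c1c(OCc9ccccc9)c(Br)c2c(c1OCc9ccccc9)[C@H](c1c(OCc9ccccc9)c(Br)c(OCc9ccccc9)c3c1O[C@H](c1ccc(OCc9ccccc9)c(OCc9ccccc9)c1)[C@H](OCc9ccccc9)[CH+]3)[C@H](OCc9ccccc9)[C@H](c1ccc(OCc9ccccc9)c(OCc9ccccc9)c1)O2 | intermediate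

20 | protected tetramer: eicosa-O-benzyl ether of the target with bromine at unit 1 C6 and C8, unit 2 C8, unit 3 C6 and unit 4 C8 | O(Cc9ccccc9)c1c(Br)c(OCc9ccccc9)c2c(c1Br)O[C@H](c1ccc(OCc9ccccc9)c(OCc9ccccc9)c1)[C@H](OCc9ccccc9)[C@@H]2c1c(OCc9ccccc9)c(Br)c2c(c1OCc9ccccc9)[C@H](c1c(OCc9ccccc9)c(Br)c(OCc9ccccc9)c3c1O[C@H](c1ccc(OCc9ccccc9)c(OCc9ccccc9)c1)[C@H](OCc9ccccc9)[C@H]3c1c(OCc9ccccc9)c(Br)c3c(c1OCc9ccccc9)C[C@@H](OCc9ccccc9)[C@@H](c1ccc(OCc9ccccc9)c(OCc9ccccc9)c1)O3)[C@H](OCc9ccccc9)[C@H](c1ccc(OCc9ccccc9)c(OCc9ccccc9)c1)O2 | intermediate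

21 | CNP0120618.3 | Oc1cc(O)c2c(c1)O[C@H](c1ccc(O)c(O)c1)[C@H](O)[C@@H]2c1c(O)cc2c(c1O)[C@H](c1c(O)cc(O)c3c1O[C@H](c1ccc(O)c(O)c1)[C@H](O)[C@H]3c1c(O)cc3c(c1O)C[C@@H](O)[C@@H](c1ccc(O)c(O)c1)O3)[C@H](O)[C@H](c1ccc(O)c(O)c1)O2 | target

**Summary**

Total step count: 16. Longest linear sequence: 12 steps (from 6 through steps 5 to 16).

Steps most likely to fail:

1. Step 15. The bulky cation may be captured too slowly by the hindered, bromine-deactivated C6 of 5 and be lost through proton loss from C3 (flav-3-ene formation) or return of 2-ethoxyethanol. The fallback sets out from 5 and 18 and comes back at 20; it turns the nucleophilic carbon into a carbon–metal bond. Compound 5 is iodinated at C6 (NIS, MeCN/CH2Cl2) to 8-bromo-6-iodo-penta-O-benzyl-(−)-epicatechin F1. Iodine–magnesium exchange (i-PrMgCl·LiCl, THF, −20 °C, iodide only) gives the arylmagnesium chloride F2, and ZnCl2 converts it into the arylzinc chloride F3. F3 and 18 with BF3·OEt2 in CH2Cl2/toluene at −78 → −20 °C should give 20, the C–Zn bond attacking cation 19 at its ipso carbon on the same open face. This is a Lewis acid-promoted substitution of a benzylic ether by an arylzinc reagent, as used for C-aryl glycosides.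

2. Step 13. Hydride abstraction may occur at the diarylmethine C4–H of unit 1 or unit 2, or oxidation may run on to the ketone, instead of clean mono-oxidation at unit 3. The fallback sets out from 2 and 13 and comes back at 17; it moves the oxidation to the monomer stage. Compound 2 with DDQ and 2-ethoxyethanol gives 4β-(2-ethoxyethoxy)-penta-O-benzyl-(−)-epicatechin F4. NBS gives its 8-bromide F5, and t-BuLi (THF, −78 °C) the 8-lithio reagent F6, which adds to 13 as in step 11 to give the bis(tertiary carbinol) carrying the C4 ether, F7. Bu3SnH with chloroacetic acid (CH2Cl2, −20 °C) should then ionise only the two bis-aryl tertiary carbinols, whose cations are far more stabilised than the secondary mono-aryl cation of the C4 ether, and so give 17.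

3. Step 11. Aryllithium 14 may act as a base toward C3–H of the ketone (loss of the 2,3-cis configuration of unit 2) or exchange lithium for the bromine of 13, while the neighbouring lithium carbinolate slows addition. The fallback sets out from 13 and comes back at 16; it reduces before adding. Bu3SnH/TFA (CH2Cl2, −40 °C) applied to 13 should reduce only the tertiary carbinol, because the 2,4,6-trioxygenated aryl ketone is a vinylogous ester and is not ionised; this gives the hydroxyl-free unit 1–unit 2 ketone F8 with 3,4-cis unit 1. Reagent 14 (1.3 equiv) then adds to F8 to give the trimer mono(tertiary carbinol) F9, and a second ionic hydrogenation gives 16.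

**Further compounds**

F1 | step 15 | 8-bromo-6-iodo-3,5,7,3',4'-penta-O-benzyl-(−)-epicatechin | O(Cc9ccccc9)c1c(I)c(OCc9ccccc9)c2c(c1Br)O[C@H](c1ccc(OCc9ccccc9)c(OCc9ccccc9)c1)[C@H](OCc9ccccc9)C2

F2 | step 15 | 6-(chloromagnesio)-8-bromo-penta-O-benzyl-(−)-epicatechin (arylmagnesium chloride) | O(Cc9ccccc9)c1c([Mg]Cl)c(OCc9ccccc9)c2c(c1Br)O[C@H](c1ccc(OCc9ccccc9)c(OCc9ccccc9)c1)[C@H](OCc9ccccc9)C2

F3 | step 15 | 6-(chlorozincio)-8-bromo-penta-O-benzyl-(−)-epicatechin (arylzinc chloride) | O(Cc9ccccc9)c1c([Zn]Cl)c(OCc9ccccc9)c2c(c1Br)O[C@H](c1ccc(OCc9ccccc9)c(OCc9ccccc9)c1)[C@H](OCc9ccccc9)C2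

F4 | step 13 | 4β-(2-ethoxyethoxy)-3,5,7,3',4'-penta-O-benzyl-(−)-epicatechin | O(Cc9ccccc9)c1cc(OCc9ccccc9)c2c(c1)O[C@H](c1ccc(OCc9ccccc9)c(OCc9ccccc9)c1)[C@H](OCc9ccccc9)[C@H]2OCCOCC

F5 | step 13 | 8-bromo-4β-(2-ethoxyethoxy)-3,5,7,3',4'-penta-O-benzyl-(−)-epicatechin | O(Cc9ccccc9)c1cc(OCc9ccccc9)c2c(c1Br)O[C@H](c1ccc(OCc9ccccc9)c(OCc9ccccc9)c1)[C@H](OCc9ccccc9)[C@H]2OCCOCC

F6 | step 13 | 8-lithio-4β-(2-ethoxyethoxy)-3,5,7,3',4'-penta-O-benzyl-(−)-epicatechin | O(Cc9ccccc9)c1cc(OCc9ccccc9)c2c(c1[Li])O[C@H](c1ccc(OCc9ccccc9)c(OCc9ccccc9)c1)[C@H](OCc9ccccc9)[C@H]2OCCOCC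

F7 | step 13 | trimer bis(tertiary carbinol) 15 carrying a 4β-(2-ethoxyethoxy) group at C4 of unit 3 | O(Cc9ccccc9)c1cc(OCc9ccccc9)c2c(c1)O[C@H](c1ccc(OCc9ccccc9)c(OCc9ccccc9)c1)[C@H](OCc9ccccc9)[C@@]2(O)c1c(OCc9ccccc9)c(Br)c2c(c1OCc9ccccc9)[C@](c1c(OCc9ccccc9)cc(OCc9ccccc9)c3c1O[C@H](c1ccc(OCc9ccccc9)c(OCc9ccccc9)c1)[C@H](OCc9ccccc9)[C@H]3OCCOCC)(O)[C@H](OCc9ccccc9)[C@H](c1ccc(OCc9ccccc9)c(OCc9ccccc9)c1)O2

F8 | step 11 | unit 1–unit 2 ketone: 13 with hydrogen in place of the unit 1 C4 hydroxyl (3,4-cis unit 1) | O(Cc9ccccc9)c1cc(OCc9ccccc9)c2c(c1)O[C@H](c1ccc(OCc9ccccc9)c(OCc9ccccc9)c1)[C@H](OCc9ccccc9)[C@@H]2c1c(OCc9ccccc9)c(Br)c2c(c1OCc9ccccc9)C(=O)[C@H](OCc9ccccc9)[C@H](c1ccc(OCc9ccccc9)c(OCc9ccccc9)c1)O2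

F9 | step 11 | trimer mono(tertiary carbinol): 16 with a hydroxyl at C4 of unit 2 | O(Cc9ccccc9)c1cc(OCc9ccccc9)c2c(c1)O[C@H](c1ccc(OCc9ccccc9)c(OCc9ccccc9)c1)[C@H](OCc9ccccc9)[C@@H]2c1c(OCc9ccccc9)c(Br)c2c(c1OCc9ccccc9)[C@](c1c(OCc9ccccc9)cc(OCc9ccccc9)c3c1O[C@H](c1ccc(OCc9ccccc9)c(OCc9ccccc9)c1)[C@H](OCc9ccccc9)C3)(O)[C@H](OCc9ccccc9)[C@H](c1ccc(OCc9ccccc9)c(OCc9ccccc9)c1)O2
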